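**Retrosynthetic overview**
Ring key: A and D are the two biaryl rings (A has OH para to the axis, D has OH ortho to the axis). B is the ring with OH next to the ether oxygen, C is the para-disubstituted ring, and the only non-aromatic ring is the 16-membered macrocycle.
Target ⇐ (O-demethylation, C=C hydrogenation) macrocyclic stilbene ⇐ (intramolecular McMurry coupling, a union of two carbonyl carbons of like polarity) open-chain dialdehyde with one CHO on ring C and one on ring D.
Enabling feature: both carbons of the C–D CH2–CH2 bridge are benzylic, one on ring C para to the ether oxygen and one on ring D ortho to the biaryl bond. Each can therefore be carried as an aryl aldehyde and turned into an arene-stabilised ketyl radical, and the saturated A–B bridge, the C–O–C hinge and the twisted A–D axis let the two ends meet.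
Dialdehyde ⇐ Heck coupling plus chemoselective alkene hydrogenation (A–B bridge) ⇐ Suzuki–Miyaura coupling (A–D biaryl) and SNAr (B–O–C ether). Both formyl groups arrive in purchased arenes and first serve as activators (SNAr on ring C, oxidative addition on ring D).
Order of rings: all four benzene rings are bought, and the macrocycle is the single ring made, closed as the last skeletal bond in step 7.

Key step: step 7

Assumption: the target SMILES carries no stereodescriptor, so the sense of twist of the A–D axis inside the macrocycle is taken as unspecified (racemic or interconverting) and no step is asked to control it.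

Step 1
Reactants: 1 5-bromo-2-methoxyphenol; 2 4-fluorobenzaldehyde
Product: 4 4-(5-bromo-2-methoxyphenoxy)benzaldehyde, via potassium phenoxide 3 (not isolated)
Conditions: K2CO3, DMF, 120 °C
Reagents that add atoms: none
Why: Nucleophilic aromatic substitution by addition–elimination, in which the para-formyl group of 2 stabilises the anionic adduct and fluoride leaves, while the aryl bromide of 1 has no acceptor group and stays untouched.

Step 2
Reactants: 5 2-bromo-5-methoxybenzaldehyde
Product: 6 1-bromo-4-methoxy-2-vinylbenzene
Conditions: MePPh3Br, KOt-Bu, THF, 0 °C to rt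
Reagents that add atoms: methyltriphenylphosphonium bromide, C[P+](c1ccccc1)(c1ccccc1)c1ccccc1.[Br-]
Why: Wittig methylenation of a non-enolisable aromatic aldehyde, which supplies one carbon of the future A–B bridge and leaves the aryl bromide alone.

Step 3
Reactants: 6 1-bromo-4-methoxy-2-vinylbenzene
Product: 7 2-(4-methoxy-2-vinylphenyl)-4,4,5,5-tetramethyl-1,3,2-dioxaborolane
Conditions: B2pin2, Pd(dppf)Cl2 (3 mol %), KOAc, 1,4-dioxane, 85 °C
Reagents that add atoms: bis(pinacolato)diboron, CC1(C)OB(OC1(C)C)B1OC(C)(C)C(C)(C)O1
Why: Miyaura borylation, in which the weak base KOAc activates the palladium bromide for boryl transfer but is too weak to trigger Suzuki homocoupling, and the vinyl group is a spectator at this temperature.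

Step 4
Reactants: 7 2-(4-methoxy-2-vinylphenyl)-4,4,5,5-tetramethyl-1,3,2-dioxaborolane; 8 2-bromo-3-methoxybenzaldehyde
Product: 9 4',6-dimethoxy-2'-vinylbiphenyl-2-carbaldehyde
Conditions: Pd(OAc)2 (3 mol %), SPhos (6 mol %), K3PO4, toluene/H2O, 90 °C
Reagents that add atoms: none
Why: Suzuki–Miyaura coupling, in which the ortho-formyl group of 8 speeds oxidative addition into the C–Br bond and the bulky, electron-rich biarylphosphine SPhos is the established answer to biaryls with three ortho substituents.

Step 5
Reactants: 9 4',6-dimethoxy-2'-vinylbiphenyl-2-carbaldehyde; 4 4-(5-bromo-2-methoxyphenoxy)benzaldehyde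
Product: 10 (E)-2'-{2-[3-(4-formylphenoxy)-4-methoxyphenyl]ethenyl}-4',6-dimethoxybiphenyl-2-carbaldehyde
Conditions: Pd(OAc)2 (5 mol %), P(o-tol)3 (10 mol %), K2CO3, n-Bu4NBr, DMF, 110 °C
Reagents that add atoms: none
Why: Mizoroki–Heck arylation, in which the arylpalladium species adds to the unsubstituted alkene terminus, syn insertion followed by syn β-hydride elimination sets the E geometry, and both formyl groups are tolerated.

Step 6
Reactants: 10 (E)-2'-{2-[3-(4-formylphenoxy)-4-methoxyphenyl]ethenyl}-4',6-dimethoxybiphenyl-2-carbaldehyde
Product: 11 2'-{2-[3-(4-formylphenoxy)-4-methoxyphenyl]ethyl}-4',6-dimethoxybiphenyl-2-carbaldehyde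
Conditions: H2 (1 atm), 10% Pd/C, Ph2S (0.05 equiv), EtOAc, rt
Reagents that add atoms: none
Why: Chemoselective heterogeneous hydrogenation on a sulfur-tempered catalyst, in which diphenyl sulfide lowers the activity of Pd/C so that the stilbene C=C is saturated while aromatic aldehydes and aryl ethers remain intact.

Step 7
Reactants: 11 2'-{2-[3-(4-formylphenoxy)-4-methoxyphenyl]ethyl}-4',6-dimethoxybiphenyl-2-carbaldehyde
Product: 13 (Z)-didehydro tri-O-methyl ether of the target (cis C=C between rings C and D), via titanium pinacolate 12 (not isolated)
Conditions: TiCl4, Zn dust, pyridine, THF, reflux 2 h; then 11 in THF by syringe pump over 15 h (pseudo-high dilution), reflux; aq K2CO3 work-up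
Reagents that add atoms: none
Why: Zinc reduces TiCl4 to low-valent titanium, which passes one electron to each formyl group of 11; the two titanium-bound benzylic ketyl radicals, carbons of the same parent polarity, recombine to the pinacolate 12, and at reflux both C–O bonds are cleaved on the oxophilic metal to leave the C=C bond of 13 and TiO2. This is the intramolecular McMurry carbonyl coupling, a reaction type with close precedent for closing macrocyclic bis(bibenzyl) and stilbenoid cyclophane rings from dialdehydes. The one ring closed is the 16-membered macrocycle, by radical–radical recombination of the two chain ends held on the same titanium surface, so no polar exo or endo trajectory is involved and the irreversible deoxygenation pays for the ring strain. The two carbinol centres of 12 are transient and vanish on deoxygenation; the alkene is expected to be Z because the two-carbon link between para-bridged ring C and ortho-bridged ring D can hardly span an E geometry, either geometry converges in step 8, and the biaryl axis is not controlled. The selectivities needed are ring closure over intermolecular coupling and aldehyde over everything else: slow addition keeps the stationary concentration of 11 very low, the flexible A–B bridge, the ether hinge and the twisted A–D axis bring the ends within reach, and the only other functions are aryl ethers that low-valent titanium leaves alone. In one operation the second bridge bond, the macrocycle and the removal of both oxygen handles come from two identical, undifferentiated formyl groups that needed no prior activation.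

Step 8
Reactants: 13 (Z)-didehydro tri-O-methyl ether of the target
Product: 14 tri-O-methyl ether of the target
Conditions: H2 (1 atm), 10% Pd/C, EtOAc, rt
Reagents that add atoms: none
Why: Catalytic hydrogenation of a strained stilbene C=C on unpoisoned Pd/C, which turns either alkene geometry into the same CH2–CH2 bridge while aryl methyl ethers and the diaryl ether are inert.

Step 9
Reactants: 14 tri-O-methyl ether of the target
Product: 16 target, via tris(dibromoboryl) ether 15 (not isolated)
Conditions: BBr3 (excess), CH2Cl2, −78 °C to rt; then H2O
Reagents that add atoms: none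
Why: Lewis-acid aryl methyl ether cleavage, in which boron binds each methoxy oxygen, bromide removes the methyl group by SN2 attack to give 15, water hydrolyses the B–O bonds, and the diaryl ether survives because it offers bromide no sp3 carbon.

**Compound list**
1 | 5-bromo-2-methoxyphenol | COc1ccc(Br)cc1O | starting material
2 | 4-fluorobenzaldehyde | O=Cc1ccc(F)cc1 | starting material
3 | potassium 5-bromo-2-methoxyphenolate (potassium phenoxide, not isolated) | COc1ccc(Br)cc1[O-].[K+] | intermediate
4 | 4-(5-bromo-2-methoxyphenoxy)benzaldehyde | COc1ccc(Br)cc1Oc1ccc(C=O)cc1 | intermediate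
5 | 2-bromo-5-methoxybenzaldehyde | COc1ccc(Br)c(C=O)c1 | starting material
6 | 1-bromo-4-methoxy-2-vinylbenzene | COc1ccc(Br)c(C=C)c1 | intermediate
7 | 2-(4-methoxy-2-vinylphenyl)-4,4,5,5-tetramethyl-1,3,2-dioxaborolane | COc1ccc(B2OC(C)(C)C(C)(C)O2)c(C=C)c1 | intermediate
8 | 2-bromo-3-methoxybenzaldehyde | COc1cccc(C=O)c1Br | starting material
9 | 4',6-dimethoxy-2'-vinylbiphenyl-2-carbaldehyde | COc1ccc(-c2c(C=O)cccc2OC)c(C=C)c1 | intermediate
10 | (E)-2'-{2-[3-(4-formylphenoxy)-4-methoxyphenyl]ethenyl}-4',6-dimethoxybiphenyl-2-carbaldehyde | COc1ccc(-c2c(C=O)cccc2OC)c(/C=C/c2ccc(OC)c(Oc3ccc(C=O)cc3)c2)c1 | intermediate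
11 | 2'-{2-[3-(4-formylphenoxy)-4-methoxyphenyl]ethyl}-4',6-dimethoxybiphenyl-2-carbaldehyde | COc1ccc(-c2c(C=O)cccc2OC)c(CCc2ccc(OC)c(Oc3ccc(C=O)cc3)c2)c1 | intermediate
12 | macrocyclic titanium pinacolate (1,2-diolate on the new C–C bond, both diastereomers, not isolated) | COc1ccc2c(c1)CCc1ccc(OC)c(c1)Oc1ccc(cc1)C3O[Ti]OC3c1cccc(OC)c1-2 | intermediate
13 | (Z)-didehydro tri-O-methyl ether of the target (cis C=C between rings C and D) | COc1ccc2c(c1)CCc1ccc(OC)c(c1)Oc1ccc(cc1)/C=C\c1cccc(OC)c1-2 | intermediate
14 | tri-O-methyl ether of the target | COc1ccc2c(c1)CCc1ccc(OC)c(c1)Oc1ccc(cc1)CCc1cccc(OC)c1-2 | intermediate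
15 | tris(dibromoboryl) ether of the target (not isolated) | BrB(Br)Oc1ccc2c(c1)CCc1ccc(OB(Br)Br)c(c1)Oc1ccc(cc1)CCc1cccc(OB(Br)Br)c1-2 | intermediate
16 | target | Oc1ccc2c(c1)CCc1ccc(O)c(c1)Oc1ccc(cc1)CCc1cccc(O)c1-2 | target

**Total step count:** 9
**Longest linear sequence:** 8 steps (steps 2 to 9, from compound 5)

**Steps most likely to fail**

Step 7 (McMurry macrocyclisation).
- Risk: intermolecular ketyl coupling to oligomers may outrun ring closure. The sequence may also stall before deoxygenation, because a strained cyclic stilbene has to be built.
- Fallback: it sets out from 11 and comes back to the route at 14, so step 8 is no longer needed. NaBH4 (MeOH/THF, 0 °C) should reduce both formyl groups to the bis(benzylic alcohol) F1. PBr3 (CH2Cl2, 0 °C) should convert that into the bis(bromomethyl) compound F2. Slow addition of F2 to sodium and tetraphenylethene in THF is an intramolecular Wurtz-type coupling known for macrocyclic bis(bibenzyl)s. It should join the same two benzylic carbons directly at the sp3 level, so no planar alkene has to be accommodated in the ring.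

Step 4 (crowded Suzuki–Miyaura coupling).
- Risk: protodeboronation of 7 and slow transmetalation onto the hindered arylpalladium bromide from 8. Both leave time for Heck-type attack on the vinyl group.
- Fallback: it sets out from 6 (step 3 is dropped) and comes back at 9. Bromine–lithium exchange (n-BuLi, THF, −78 °C) should give the aryllithium F3, and ZnCl2 should turn it into the arylzinc chloride F4. Negishi coupling of F4 with 8 (Pd2(dba)3, SPhos, THF, 50 °C) should then form the biaryl bond under anhydrous, base-free conditions. The faster zinc-to-palladium transfer copes better with three ortho substituents, and the formyl group of 8 is tolerated.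

Step 5 (Heck coupling).
- Risk: sluggish oxidative addition of the electron-rich bromide 4, so that thermal oligomerisation of styrene 9 or arylation at the internal alkene carbon takes over.
- Fallback: it sets out from 9 and comes back at 10. Cross-metathesis of 9 with vinylboronic acid pinacol ester (second-generation Grubbs catalyst, CH2Cl2, reflux) should give the (E)-styrylboronate F5. Suzuki–Miyaura coupling of F5 with 4 (Pd(dppf)Cl2, K3PO4, 1,4-dioxane/H2O, 80 °C) should then deliver the E-stilbene with the regiochemistry fixed by the C–B bond.

**Further compounds**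
F1 | step 7 | bis(benzylic alcohol): 2'-{2-[3-(4-(hydroxymethyl)phenoxy)-4-methoxyphenyl]ethyl}-4',6-dimethoxybiphenyl-2-methanol | COc1ccc(-c2c(CO)cccc2OC)c(CCc2ccc(OC)c(Oc3ccc(CO)cc3)c2)c1
F2 | step 7 | bis(bromomethyl) compound: 2-(bromomethyl)-2'-{2-[3-(4-(bromomethyl)phenoxy)-4-methoxyphenyl]ethyl}-4',6-dimethoxybiphenyl | COc1ccc(-c2c(CBr)cccc2OC)c(CCc2ccc(OC)c(Oc3ccc(CBr)cc3)c2)c1
F3 | step 4 | aryllithium: (4-methoxy-2-vinylphenyl)lithium | [Li]c1ccc(OC)cc1C=C
F4 | step 4 | arylzinc chloride: (4-methoxy-2-vinylphenyl)zinc chloride | Cl[Zn]c1ccc(OC)cc1C=C
F5 | step 5 | (E)-styrylboronate: (E)-4',6-dimethoxy-2'-[2-(4,4,5,5-tetramethyl-1,3,2-dioxaborolan-2-yl)ethenyl]biphenyl-2-carbaldehyde | COc1ccc(-c2c(C=O)cccc2OC)c(/C=C/B2OC(C)(C)C(C)(C)O2)c1
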